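**Retrosynthetic overview**
- Rhoiptelol B ⇐ global hydrogenolysis of its tri-O-benzyl ether; the axial C4–OH ⇐ L-Selectride reduction of a 2,6-cis-oxan-4-one.
- The oxane ring (the only ring formed) ⇐ reversible 6-endo oxa-Michael closure (O1–C2 bond) of a β-hydroxy styryl enone, giving the 2,6-cis product under thermodynamic control.
- β-Hydroxy enone ⇐ chelation-controlled Mukaiyama aldol (C5–C6 bond) of the 2-silyloxydiene from O-benzyl dehydrozingerone with an (S)-α-benzyloxy aldehyde.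
- Aldehyde ⇐ methyl (S)-4-hydroxyphenyllactate (L-tyrosine pool), the only source of chirality; the other three stereocentres are relayed from it.
- Both arenes are bought; ring order is simply: oxane ring closed at step 6.

Assumption: dehydrozingerone and methyl (S)-3-(4-hydroxyphenyl)lactate are taken as catalogue compounds. Ring numbering used below: O1, C2 (aryl), C4 (OH), C6 (side chain), C1′ (side-chain carbinol); target = (2R,4S,6S,1′S), 2,6-cis with 4-OH trans to both.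

**Step 1**
Reactants: 1 dehydrozingerone, (E)-4-(4-hydroxy-3-methoxyphenyl)but-3-en-2-one
Product: 2 (E)-4-[4-(benzyloxy)-3-methoxyphenyl]but-3-en-2-one
Conditions: BnBr, K2CO3, acetone, reflux
Reagents that add atoms: benzyl bromide, BrCc1ccccc1
Why: Williamson ether synthesis on the phenoxide, the only acidic site, leaves the E-enone untouched and creates no stereocentre.

**Step 2**
Reactants: 2 (E)-4-[4-(benzyloxy)-3-methoxyphenyl]but-3-en-2-one
Product: 3 {[(3E)-4-[4-(benzyloxy)-3-methoxyphenyl]buta-1,3-dien-2-yl]oxy}trimethylsilane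
Conditions: TMSOTf, Et3N, CH2Cl2, 0 °C; pentane/cold NaHCO3 work-up, used crude
Reagents that add atoms: trimethylsilyl trifluoromethanesulfonate, C[Si](C)(C)OS(=O)(=O)C(F)(F)F
Why: Soft enolisation and O-silylation (silyl enol ether formation) can only occur at the methyl group, so a single 2-silyloxydiene forms with the E-styryl geometry retained.

**Step 3**
Reactants: 4 methyl (2S)-2-hydroxy-3-(4-hydroxyphenyl)propanoate
Product: 5 methyl (2S)-2-(benzyloxy)-3-[4-(benzyloxy)phenyl]propanoate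
Conditions: BnBr (3 equiv), Ag2O (2.5 equiv), CH2Cl2, rt, dark
Reagents that add atoms: benzyl bromide, BrCc1ccccc1
Why: Silver(I) oxide-mediated Williamson-type benzylation etherifies both the phenol and the α-hydroxy ester without a strong base, so the chiral-pool (S) centre is not epimerised.

**Step 4**
Reactants: 5 methyl (2S)-2-(benzyloxy)-3-[4-(benzyloxy)phenyl]propanoate
Product: 6 (2S)-2-(benzyloxy)-3-[4-(benzyloxy)phenyl]propanal
Conditions: DIBAL-H (1.1 equiv), CH2Cl2, −78 °C; MeOH then Rochelle salt; used at once without chromatography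
Reagents that add atoms: none
Why: Partial DIBAL reduction of an α-alkoxy ester stops at the chelated tetrahedral aluminate at −78 °C and releases the aldehyde only on work-up, keeping the (S) centre intact.

**Step 5**
Reactants: 3 {[(3E)-4-[4-(benzyloxy)-3-methoxyphenyl]buta-1,3-dien-2-yl]oxy}trimethylsilane; 6 (2S)-2-(benzyloxy)-3-[4-(benzyloxy)phenyl]propanal
Product: 8 (1E,5S,6S)-6-(benzyloxy)-1-[4-(benzyloxy)-3-methoxyphenyl]-7-[4-(benzyloxy)phenyl]-5-hydroxyhept-1-en-3-one, via (1E,5S,6S)-6-(benzyloxy)-1-[4-(benzyloxy)-3-methoxyphenyl]-7-[4-(benzyloxy)phenyl]-5-[(trimethylsilyl)oxy]hept-1-en-3-one 7 (not isolated)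
Conditions: 6 + MgBr2·OEt2 (3 equiv), CH2Cl2, −78 °C; add 3 (1.5 equiv), −78 → −20 °C; then 1 M HCl, THF, 0 °C
Reagents that add atoms: none
Why: In this chelation-controlled Mukaiyama aldol the Mg(II) bridges the aldehyde and α-OBn oxygens (Cram chelate) and the enol silane attacks anti to the CH2Ar group, giving the syn (threo) 5S,6S adduct, whose O-TMS ether is cleaved in the acidic work-up.

**Step 6**
Reactants: 8 (1E,5S,6S)-6-(benzyloxy)-1-[4-(benzyloxy)-3-methoxyphenyl]-7-[4-(benzyloxy)phenyl]-5-hydroxyhept-1-en-3-one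
Product: 9 (2R,6S)-2-[4-(benzyloxy)-3-methoxyphenyl]-6-{(1S)-1-(benzyloxy)-2-[4-(benzyloxy)phenyl]ethyl}oxan-4-one (2,6-cis)
Conditions: Amberlyst-15, CH2Cl2, rt
Reagents that add atoms: none
Why: The acid-catalysed 6-endo-trig intramolecular oxa-Michael addition is reversible, so it settles in the chair with aryl and side chain both equatorial, setting C2 (R) cis to the existing C6 centre.

**Step 7**
Reactants: 9 (2R,6S)-2-[4-(benzyloxy)-3-methoxyphenyl]-6-{(1S)-1-(benzyloxy)-2-[4-(benzyloxy)phenyl]ethyl}oxan-4-one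
Product: 10 (2R,4S,6S)-2-[4-(benzyloxy)-3-methoxyphenyl]-6-{(1S)-1-(benzyloxy)-2-[4-(benzyloxy)phenyl]ethyl}oxan-4-ol (4-OH axial, trans to both ring substituents)
Conditions: L-Selectride (1.3 equiv), THF, −78 °C; then H2O
Reagents that add atoms: none
Why: In this bulky-hydride ketone reduction L-Selectride attacks the 2,6-diequatorial chair from the equatorial direction, away from the axial hydrogens at C2 and C6, giving the axial (4S) alcohol.

**Step 8**
Reactants: 10 (2R,4S,6S)-2-[4-(benzyloxy)-3-methoxyphenyl]-6-{(1S)-1-(benzyloxy)-2-[4-(benzyloxy)phenyl]ethyl}oxan-4-ol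
Product: 11 rhoiptelol B, (2R,4S,6S)-2-(4-hydroxy-3-methoxyphenyl)-6-[(1S)-1-hydroxy-2-(4-hydroxyphenyl)ethyl]oxan-4-ol
Conditions: H2 (1 atm), 10% Pd/C, EtOAc, rt; stopped as soon as 10 is consumed
Reagents that add atoms: none
Why: Catalytic hydrogenolysis cleaves the three O-benzyl ethers under neutral conditions that touch no stereocentre and, with short contact in EtOAc, spare the ring benzylic C2–O bond.

**Compound list**
1 | dehydrozingerone, (E)-4-(4-hydroxy-3-methoxyphenyl)but-3-en-2-one | CC(=O)/C=C/c1ccc(O)c(OC)c1 | starting material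
2 | (E)-4-[4-(benzyloxy)-3-methoxyphenyl]but-3-en-2-one | CC(=O)/C=C/c1ccc(OCc2ccccc2)c(OC)c1 | intermediate
3 | {[(3E)-4-[4-(benzyloxy)-3-methoxyphenyl]buta-1,3-dien-2-yl]oxy}trimethylsilane | C=C(O[Si](C)(C)C)/C=C/c1ccc(OCc2ccccc2)c(OC)c1 | intermediate
4 | methyl (2S)-2-hydroxy-3-(4-hydroxyphenyl)propanoate | COC(=O)[C@@H](O)Cc1ccc(O)cc1 | starting material
5 | methyl (2S)-2-(benzyloxy)-3-[4-(benzyloxy)phenyl]propanoate | COC(=O)[C@@H](OCc1ccccc1)Cc1ccc(OCc2ccccc2)cc1 | intermediate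
6 | (2S)-2-(benzyloxy)-3-[4-(benzyloxy)phenyl]propanal | O=C[C@@H](OCc1ccccc1)Cc1ccc(OCc2ccccc2)cc1 | intermediate
7 | (1E,5S,6S)-6-(benzyloxy)-1-[4-(benzyloxy)-3-methoxyphenyl]-7-[4-(benzyloxy)phenyl]-5-[(trimethylsilyl)oxy]hept-1-en-3-one | COc1cc(/C=C/C(=O)C[C@H](O[Si](C)(C)C)[C@@H](OCc2ccccc2)Cc2ccc(OCc3ccccc3)cc2)ccc1OCc1ccccc1 | intermediate (not isolated)
8 | (1E,5S,6S)-6-(benzyloxy)-1-[4-(benzyloxy)-3-methoxyphenyl]-7-[4-(benzyloxy)phenyl]-5-hydroxyhept-1-en-3-one | COc1cc(/C=C/C(=O)C[C@H](O)[C@@H](OCc2ccccc2)Cc2ccc(OCc3ccccc3)cc2)ccc1OCc1ccccc1 | intermediate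
9 | (2R,6S)-2-[4-(benzyloxy)-3-methoxyphenyl]-6-{(1S)-1-(benzyloxy)-2-[4-(benzyloxy)phenyl]ethyl}oxan-4-one | COc1cc([C@H]2CC(=O)C[C@@H]([C@@H](OCc3ccccc3)Cc3ccc(OCc4ccccc4)cc3)O2)ccc1OCc1ccccc1 | intermediate
10 | (2R,4S,6S)-2-[4-(benzyloxy)-3-methoxyphenyl]-6-{(1S)-1-(benzyloxy)-2-[4-(benzyloxy)phenyl]ethyl}oxan-4-ol | COc1cc([C@H]2C[C@H](O)C[C@@H]([C@@H](OCc3ccccc3)Cc3ccc(OCc4ccccc4)cc3)O2)ccc1OCc1ccccc1 | intermediate
11 | rhoiptelol B, (2R,4S,6S)-2-(4-hydroxy-3-methoxyphenyl)-6-[(1S)-1-hydroxy-2-(4-hydroxyphenyl)ethyl]oxan-4-ol | COc1cc([C@H]2C[C@H](O)C[C@@H]([C@@H](O)Cc3ccc(O)cc3)O2)ccc1O | target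

**Totals**
Total step count: 8. Longest linear sequence: 6 steps (4 → 5 → 6 → 8 → 9 → 10 → 11, or equally 1 → 2 → 3 → 8 → 9 → 10 → 11).

**Three steps most likely to fail, with fallbacks**

Step 5 (Mukaiyama aldol). The risks are the lability of silyloxydiene 3, incomplete chelation control and epimerisation of 6. The fallback sets out from 6 and comes back at 9, bypassing both 3 and the oxa-Michael step. Keck allylation of 6 (allyltributylstannane, MgBr2·OEt2, CH2Cl2, −78 °C) gives, under chelation control, the syn homoallylic alcohol (2S,3S)-2-(benzyloxy)-1-[4-(benzyloxy)phenyl]hex-5-en-3-ol F1. Prins cyclisation of F1 with commercial 4-(benzyloxy)-3-methoxybenzaldehyde (TFA, CH2Cl2, 0 °C → rt) closes the ring through a chair oxocarbenium ion with equatorial trapping, giving the all-cis ester (2R,4R,6S)-2-[4-(benzyloxy)-3-methoxyphenyl]-6-{(1S)-1-(benzyloxy)-2-[4-(benzyloxy)phenyl]ethyl}oxan-4-yl trifluoroacetate F2. Methanolysis (K2CO3, MeOH) gives the all-cis alcohol (2R,4R,6S)-2-[4-(benzyloxy)-3-methoxyphenyl]-6-{(1S)-1-(benzyloxy)-2-[4-(benzyloxy)phenyl]ethyl}oxan-4-ol F3, and Dess–Martin oxidation of F3 gives ketone 9.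

Step 6 (oxa-Michael). The risks are an unfavourable ring/chain equilibrium for the electron-rich styryl ketone and acid-promoted dehydration of the β-hydroxy ketone. The fallback sets out from 8 and comes back at 9 and replaces the reversible addition by an irreversible oxidative closure. Pd(II)-catalysed Wacker-type 6-endo cyclisation of 8 (PdCl2 cat., CuCl, Na2HPO4, O2, DME, 50 °C) gives the dihydropyranone (2S)-2-{(1S)-1-(benzyloxy)-2-[4-(benzyloxy)phenyl]ethyl}-6-[4-(benzyloxy)-3-methoxyphenyl]-2,3-dihydro-4H-pyran-4-one F4. Conjugate reduction of F4 (L-Selectride, 1 equiv, THF, −78 °C, or Stryker's reagent) delivers hydride axially to the aryl-bearing carbon and gives the 2,6-cis ketone 9.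

Step 8 (hydrogenolysis). The risk is reductive opening of the benzylic C2–O bond of the electron-rich 2-aryl oxane. The fallback sets out from 10 and comes back at 11 and is non-reductive: Lewis-acid debenzylation with BCl3 and pentamethylbenzene as benzyl-cation scavenger (CH2Cl2, −78 °C). It makes no new compound (F0).

**Further compounds**
F1 | step 5 | (2S,3S)-2-(benzyloxy)-1-[4-(benzyloxy)phenyl]hex-5-en-3-ol | C=CC[C@H](O)[C@@H](OCc1ccccc1)Cc1ccc(OCc2ccccc2)cc1
F2 | step 5 | (2R,4R,6S)-2-[4-(benzyloxy)-3-methoxyphenyl]-6-{(1S)-1-(benzyloxy)-2-[4-(benzyloxy)phenyl]ethyl}oxan-4-yl trifluoroacetate | COc1cc([C@H]2C[C@@H](OC(=O)C(F)(F)F)C[C@@H]([C@@H](OCc3ccccc3)Cc3ccc(OCc4ccccc4)cc3)O2)ccc1OCc1ccccc1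
F3 | step 5 | (2R,4R,6S)-2-[4-(benzyloxy)-3-methoxyphenyl]-6-{(1S)-1-(benzyloxy)-2-[4-(benzyloxy)phenyl]ethyl}oxan-4-ol | COc1cc([C@H]2C[C@@H](O)C[C@@H]([C@@H](OCc3ccccc3)Cc3ccc(OCc4ccccc4)cc3)O2)ccc1OCc1ccccc1
F4 | step 6 | (2S)-2-{(1S)-1-(benzyloxy)-2-[4-(benzyloxy)phenyl]ethyl}-6-[4-(benzyloxy)-3-methoxyphenyl]-2,3-dihydro-4H-pyran-4-one | COc1cc(C2=CC(=O)C[C@@H]([C@@H](OCc3ccccc3)Cc3ccc(OCc4ccccc4)cc3)O2)ccc1OCc1ccccc1
F0 | step 8 | none | none
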